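**Strategy.** The cyclohexene ring (C3a–C4–C5–C6=C7–C7a, indene numbering) is a Diels–Alder retron: its C6=C7 alkene lies between C5 and C7a, and C4 carries the carboxyl carbon. Cutting C3a–C7a and C4–C5 unravels the bicycle to an acyclic (2E,7E,9E,11E)-tetraenal in which only the C1-ethyl, C3-methyl and a silyl-protected C2 carbinol stereocentres are preset. A tandem Wittig olefination/intramolecular Diels–Alder reaction then closes the cyclohexene last, creates the cyclopentane through the same C3a–C7a bond, and sets C3a, C4, C5 and C7a, including the vicinal quaternary pair, in one operation. Oxidation-level adjustments finish the synthesis.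

Key step: step 12

Remark: ring atoms carry 1H-indene numbering throughout, TBS means tert-butyldimethylsilyl, and the formyl-stabilised ylides 10 and 12 are treated as purchasable reagents.

**Step 1**
Reactants: 1 (R)-4-benzyl-1,3-thiazolidine-2-thione; 2 butanoyl chloride
Product: 3 (R)-4-benzyl-3-butanoyl-1,3-thiazolidine-2-thione
Conditions: Et3N, DMAP (cat.), CH2Cl2, 0 °C → rt
Reagents that add atoms: none
Why: DMAP-catalysed N-acylation of the thiazolidinethione by the acid chloride should give the imide without touching the benzyl-bearing stereocentre.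

**Step 2**
Reactants: 4 methyl (S)-3-hydroxy-2-methylpropanoate
Product: 5 methyl (S)-3-(TBS-oxy)-2-methylpropanoate
Conditions: TBSCl, imidazole, DMF, 0 °C → rt
Reagents that add atoms: tert-butyldimethylsilyl chloride, CC(C)(C)[Si](C)(C)Cl
Why: Imidazole-mediated silylation of the primary alcohol (Corey protocol) should proceed under conditions too mild to enolise the ester.

**Step 3**
Reactants: 5 methyl (S)-3-(TBS-oxy)-2-methylpropanoate
Product: 6 (S)-3-(TBS-oxy)-2-methylpropanal
Conditions: i-Bu2AlH (1.1 equiv), CH2Cl2, −78 °C; MeOH, aq. potassium sodium tartrate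
Reagents that add atoms: none
Why: Partial ester reduction should stop at the aldehyde because the aluminium hemiacetal is stable at −78 °C and collapses only on work-up; the crude aldehyde is used at once so that the α-stereocentre is retained.

**Step 4**
Reactants: 3 (R)-4-benzyl-3-butanoyl-1,3-thiazolidine-2-thione; 6 (S)-3-(TBS-oxy)-2-methylpropanal
Product: 7 (R)-4-benzyl-3-[(2R,3S,4S)-5-(TBS-oxy)-2-ethyl-3-hydroxy-4-methylpentanoyl]-1,3-thiazolidine-2-thione
Conditions: TiCl4 (1.05 equiv), i-Pr2NEt (1.1 equiv), N-methyl-2-pyrrolidone (1.1 equiv), CH2Cl2, 0 °C; then 6, −78 → 0 °C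
Reagents that add atoms: none
Why: In this Crimmins titanium-enolate aldol (Evans-syn mode) the chlorotitanium Z-enolate should react through a Zimmerman–Traxler transition state whose face is fixed by the (R)-benzyl auxiliary, setting C2 (R) and C3 (S) syn, while the 3,4-anti relation is the anti-Felkin outcome that Z-enolates prefer with α-methyl aldehydes, so both controls are matched.

**Step 5**
Reactants: 7 aldol adduct
Product: 8 (R)-4-benzyl-3-[(2R,3S,4S)-3,5-bis(TBS-oxy)-2-ethyl-4-methylpentanoyl]-1,3-thiazolidine-2-thione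
Conditions: TBSOTf, 2,6-lutidine, CH2Cl2, −78 → 0 °C
Reagents that add atoms: tert-butyldimethylsilyl trifluoromethanesulfonate, CC(C)(C)[Si](C)(C)OS(=O)(=O)C(F)(F)F
Why: Silyl triflate silylation should cap the hindered secondary alcohol and block retro-aldol cleavage in the later steps.

**Step 6**
Reactants: 8 bis-silylated imide
Product: 9 (2R,3S,4S)-3,5-bis(TBS-oxy)-2-ethyl-4-methylpentanal
Conditions: i-Bu2AlH, CH2Cl2, −78 °C; aq. potassium sodium tartrate
Reagents that add atoms: none
Why: N-Acylthiazolidinethiones are reduced by i-Bu2AlH directly to aldehydes through a stable tetrahedral intermediate that releases the auxiliary on work-up, so the α-ethyl stereocentre should survive at −78 °C.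

**Step 7**
Reactants: 9 (2R,3S,4S)-3,5-bis(TBS-oxy)-2-ethyl-4-methylpentanal; 10 2-(triphenylphosphoranylidene)propanal
Product: 11 (2E,4S,5R,6S)-5,7-bis(TBS-oxy)-4-ethyl-2,6-dimethylhept-2-enal
Conditions: toluene, 90 °C
Reagents that add atoms: none
Why: Wittig olefination with a formyl-stabilised ylide should give the trisubstituted (E)-enal under thermodynamic oxaphosphetane control, and the weakly basic ylide should not epimerise the α-centre.

**Step 8**
Reactants: 11 enal; 12 2-(triphenylphosphoranylidene)butanal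
Product: 13 (2E,4E,6S,7R,8S)-7,9-bis(TBS-oxy)-2,6-diethyl-4,8-dimethylnona-2,4-dienal
Conditions: toluene, 110 °C
Reagents that add atoms: none
Why: A second E-selective Wittig homologation with the α-ethyl formyl ylide should stop at the dienal, which is less electrophilic than the starting enal.

**Step 9**
Reactants: 13 dienal; 14 diethyl benzylphosphonate
Product: 15 [(1E,3E,5E,7S,8R,9S)-8,10-bis(TBS-oxy)-3,7-diethyl-5,9-dimethyldeca-1,3,5-trien-1-yl]benzene
Conditions: NaN(SiMe3)2, THF, −78 → 0 °C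
Reagents that add atoms: none
Why: Horner–Wadsworth–Emmons reaction of the benzylphosphonate anion should add 1,2 to the dienal and deliver the (E)-styryl unit by reversible addition and syn-elimination.

**Step 10**
Reactants: 15 bis-silyl triene
Product: 16 (2S,3R,4S,5E,7E,9E)-3-(TBS-oxy)-4,8-diethyl-2,6-dimethyl-10-phenyldeca-5,7,9-trien-1-ol
Conditions: HF·pyridine, pyridine, THF, 0 °C → rt
Reagents that add atoms: none
Why: Buffered fluoride desilylation should discriminate sterically, cleaving the unhindered primary silyl ether far faster than the secondary one flanked by two branched carbons.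

**Step 11**
Reactants: 16 primary alcohol
Product: 17 (2R,3R,4S,5E,7E,9E)-3-(TBS-oxy)-4,8-diethyl-2,6-dimethyl-10-phenyldeca-5,7,9-trienal
Conditions: Dess–Martin periodinane, NaHCO3, CH2Cl2, 0 °C → rt
Reagents that add atoms: none
Why: Buffered Dess–Martin oxidation should give the α-methyl aldehyde without epimerisation and without touching the triene.

**Step 12**
Reactants: 17 trienal; 12 2-(triphenylphosphoranylidene)butanal
Product: 19 (1S,2S,3S,3aR,4R,5S,7aR)-2-(TBS-oxy)-1,4,5-triethyl-3,7-dimethyl-5-[(E)-2-phenylethenyl]-2,3,3a,4,5,7a-hexahydro-1H-indene-4-carbaldehyde, via acyclic tetraenal 18 (not isolated)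
Conditions: toluene, BHT (cat.), 90 → 110 °C
Reagents that add atoms: none
Why: The stabilised ylide converts aldehyde 17 through an oxaphosphetane into the (E)-2-ethyl enal 18, whose (7E,9E)-diene and enal then undergo a thermal, concerted suprafacial [4+2] cycloaddition; the closest known reaction type is the tandem Wittig/intramolecular Diels–Alder reaction of 1,3,8-nonatrienes to trans-hydrindenes. The cyclohexene is closed by the cycloaddition itself (bonds C3a–C7a and C4–C5), and the cyclopentane forms as the three-atom-tether ring through the same C3a–C7a bond (type 1 intramolecular mode, fused). C4 and C5 are fixed stereospecifically by the E geometries of the enal and of the styryl-bearing diene terminus, and the trans ring fusion at C3a/C7a follows from the transition state with the formyl group endo. The absolute face is dictated by A(1,3) strain: C1–H eclipses the diene methyl and C3–H eclipses the dienophile ethyl, which turns the C1-ethyl and C3-methyl groups to the outside of the folding tether, and because these groups are anti both preferences select the same transition state. The step needs E-selective olefination, use of the proximal diene, endo and facial selectivity, and chemoselectivity; the stabilised ylide, the three-atom tether, the doubly allylic-strain-controlled fold and the inert neopentylic product aldehyde should secure these in turn.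

**Step 13**
Reactants: 19 silyl-protected cycloadduct
Product: 20 (1S,2S,3S,3aR,4R,5S,7aR)-1,4,5-triethyl-2-hydroxy-3,7-dimethyl-5-[(E)-2-phenylethenyl]-2,3,3a,4,5,7a-hexahydro-1H-indene-4-carbaldehyde
Conditions: 48% aq. HF, MeCN, 0 °C → rt
Reagents that add atoms: none
Why: Acidic fluoride desilylation should free the hindered secondary alcohol; the aldehyde is non-enolisable and cannot form a lactol because the C2 oxygen and C4 lie on opposite faces of the cyclopentane.

**Step 14**
Reactants: 20 hydroxy aldehyde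
Product: 21 (1S,3S,3aR,4R,5S,7aR)-1,4,5-triethyl-3,7-dimethyl-2-oxo-5-[(E)-2-phenylethenyl]-2,3,3a,4,5,7a-hexahydro-1H-indene-4-carbaldehyde
Conditions: Dess–Martin periodinane, NaHCO3, CH2Cl2, 0 °C → rt
Reagents that add atoms: none
Why: Buffered Dess–Martin oxidation should give the cyclopentanone, whose C1 and C3 substituents already sit trans to the adjacent ring-fusion bonds and are therefore not expected to epimerise.

**Step 15**
Reactants: 21 keto aldehyde
Product: 22 (1S,3S,3aR,4R,5S,7aR)-1,4,5-triethyl-3,7-dimethyl-2-oxo-5-[(E)-2-phenylethenyl]-2,3,3a,4,5,7a-hexahydro-1H-indene-4-carboxylic acid (target)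
Conditions: NaClO2, NaH2PO4, 2-methyl-2-butene, t-BuOH/H2O, 0 °C → rt
Reagents that add atoms: sodium chlorite, [Na+].[O-]Cl=O
Why: Pinnick oxidation should convert the aldehyde on quaternary C4 to the acid, with 2-methyl-2-butene scavenging hypochlorous acid so that the ring alkene and styrene are spared.

**Compound list**

1 | (R)-4-benzyl-1,3-thiazolidine-2-thione | S=C1SC[C@@H](Cc2ccccc2)N1 | starting material
2 | butanoyl chloride | CCCC(Cl)=O | starting material
3 | (R)-4-benzyl-3-butanoyl-1,3-thiazolidine-2-thione | CCCC(=O)N1[C@H](Cc2ccccc2)CSC1=S | intermediate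
4 | methyl (S)-3-hydroxy-2-methylpropanoate | COC(=O)[C@@H](C)CO | starting material
5 | methyl (S)-3-(TBS-oxy)-2-methylpropanoate | COC(=O)[C@@H](C)CO[Si](C)(C)C(C)(C)C | intermediate
6 | (S)-3-(TBS-oxy)-2-methylpropanal | O=C[C@@H](C)CO[Si](C)(C)C(C)(C)C | intermediate
7 | (R)-4-benzyl-3-[(2R,3S,4S)-5-(TBS-oxy)-2-ethyl-3-hydroxy-4-methylpentanoyl]-1,3-thiazolidine-2-thione | CC[C@@H](C(=O)N1[C@H](Cc2ccccc2)CSC1=S)[C@@H](O)[C@@H](C)CO[Si](C)(C)C(C)(C)C | intermediate
8 | (R)-4-benzyl-3-[(2R,3S,4S)-3,5-bis(TBS-oxy)-2-ethyl-4-methylpentanoyl]-1,3-thiazolidine-2-thione | CC[C@@H](C(=O)N1[C@H](Cc2ccccc2)CSC1=S)[C@@H](O[Si](C)(C)C(C)(C)C)[C@@H](C)CO[Si](C)(C)C(C)(C)C | intermediate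
9 | (2R,3S,4S)-3,5-bis(TBS-oxy)-2-ethyl-4-methylpentanal | CC[C@@H](C=O)[C@@H](O[Si](C)(C)C(C)(C)C)[C@@H](C)CO[Si](C)(C)C(C)(C)C | intermediate
10 | 2-(triphenylphosphoranylidene)propanal | CC(C=O)=P(c1ccccc1)(c1ccccc1)c1ccccc1 | starting material
11 | (2E,4S,5R,6S)-5,7-bis(TBS-oxy)-4-ethyl-2,6-dimethylhept-2-enal | CC[C@@H](/C=C(C)/C=O)[C@@H](O[Si](C)(C)C(C)(C)C)[C@@H](C)CO[Si](C)(C)C(C)(C)C | intermediate
12 | 2-(triphenylphosphoranylidene)butanal | CCC(C=O)=P(c1ccccc1)(c1ccccc1)c1ccccc1 | starting material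
13 | (2E,4E,6S,7R,8S)-7,9-bis(TBS-oxy)-2,6-diethyl-4,8-dimethylnona-2,4-dienal | CC[C@@H](/C=C(C)/C=C(CC)/C=O)[C@@H](O[Si](C)(C)C(C)(C)C)[C@@H](C)CO[Si](C)(C)C(C)(C)C | intermediate
14 | diethyl benzylphosphonate | CCOP(=O)(Cc1ccccc1)OCC | starting material
15 | [(1E,3E,5E,7S,8R,9S)-8,10-bis(TBS-oxy)-3,7-diethyl-5,9-dimethyldeca-1,3,5-trien-1-yl]benzene | CC[C@@H](/C=C(C)/C=C(CC)/C=C/c1ccccc1)[C@@H](O[Si](C)(C)C(C)(C)C)[C@@H](C)CO[Si](C)(C)C(C)(C)C | intermediate
16 | (2S,3R,4S,5E,7E,9E)-3-(TBS-oxy)-4,8-diethyl-2,6-dimethyl-10-phenyldeca-5,7,9-trien-1-ol | CC[C@@H](/C=C(C)/C=C(CC)/C=C/c1ccccc1)[C@@H](O[Si](C)(C)C(C)(C)C)[C@@H](C)CO | intermediate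
17 | (2R,3R,4S,5E,7E,9E)-3-(TBS-oxy)-4,8-diethyl-2,6-dimethyl-10-phenyldeca-5,7,9-trienal | CC[C@@H](/C=C(C)/C=C(CC)/C=C/c1ccccc1)[C@@H](O[Si](C)(C)C(C)(C)C)[C@@H](C)C=O | intermediate
18 | (2E,4S,5S,6S,7E,9E,11E)-5-(TBS-oxy)-2,6,10-triethyl-4,8-dimethyl-12-phenyldodeca-2,7,9,11-tetraenal (not isolated) | CC[C@@H](/C=C(C)/C=C(CC)/C=C/c1ccccc1)[C@@H](O[Si](C)(C)C(C)(C)C)[C@@H](C)/C=C(\CC)C=O | intermediate
19 | (1S,2S,3S,3aR,4R,5S,7aR)-2-(TBS-oxy)-1,4,5-triethyl-3,7-dimethyl-5-[(E)-2-phenylethenyl]-2,3,3a,4,5,7a-hexahydro-1H-indene-4-carbaldehyde | CC[C@@H]1[C@@H](O[Si](C)(C)C(C)(C)C)[C@@H](C)[C@H]2[C@H]1C(C)=C[C@@](/C=C/c1ccccc1)(CC)[C@]2(CC)C=O | intermediate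
20 | (1S,2S,3S,3aR,4R,5S,7aR)-1,4,5-triethyl-2-hydroxy-3,7-dimethyl-5-[(E)-2-phenylethenyl]-2,3,3a,4,5,7a-hexahydro-1H-indene-4-carbaldehyde | CC[C@@H]1[C@@H](O)[C@@H](C)[C@H]2[C@H]1C(C)=C[C@@](/C=C/c1ccccc1)(CC)[C@]2(CC)C=O | intermediate
21 | (1S,3S,3aR,4R,5S,7aR)-1,4,5-triethyl-3,7-dimethyl-2-oxo-5-[(E)-2-phenylethenyl]-2,3,3a,4,5,7a-hexahydro-1H-indene-4-carbaldehyde | CC[C@@H]1C(=O)[C@@H](C)[C@H]2[C@H]1C(C)=C[C@@](/C=C/c1ccccc1)(CC)[C@]2(CC)C=O | intermediate
22 | (1S,3S,3aR,4R,5S,7aR)-1,4,5-triethyl-3,7-dimethyl-2-oxo-5-[(E)-2-phenylethenyl]-2,3,3a,4,5,7a-hexahydro-1H-indene-4-carboxylic acid | CC[C@@H]1C(=O)[C@@H](C)[C@H]2[C@H]1C(C)=C[C@@](/C=C/c1ccccc1)(CC)[C@]2(CC)C(=O)O | target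

**Step count and risks**

Total step count: 15. Longest linear sequence: 14 steps (steps 2–15, from 4 to 22).

Step 12 (key step). The weakly nucleophilic formyl ylide may olefinate the branched aldehyde too slowly, so that α-epimerisation of 17 or further homologation of 18 competes with cycloaddition. The fallback sets out from 17 and comes back at 19. The more nucleophilic ester ylide ethyl 2-(triphenylphosphoranylidene)butanoate F1 (from ethyl 2-bromobutanoate and PPh3, then aqueous NaOH) should olefinate 17 at about 50 °C to give ethyl (2E,4S,5S,6S,7E,9E,11E)-5-(TBS-oxy)-2,6,10-triethyl-4,8-dimethyl-12-phenyldodeca-2,7,9,11-tetraenoate F2. This ester is then cyclised in a separate thermal Diels–Alder operation (toluene, BHT, 130 °C) to the ethyl hexahydroindene-4-carboxylate F3. Reduction with LiAlH4 should give the neopentylic hexahydroinden-4-ylmethanol F4, and Dess–Martin oxidation returns aldehyde 19.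

Step 8. The conjugated enal 11 is a poor electrophile for the formyl ylide, so conversion may stall or a second homologation may set in on prolonged heating. The fallback sets out from 11 and comes back at 13. A Horner–Wadsworth–Emmons reaction with triethyl 2-phosphonobutanoate (NaH, THF, 0 °C) should give ethyl (2E,4E,6S,7R,8S)-7,9-bis(TBS-oxy)-2,6-diethyl-4,8-dimethylnona-2,4-dienoate F5. Reduction with i-Bu2AlH gives (2E,4E,6S,7R,8S)-7,9-bis(TBS-oxy)-2,6-diethyl-4,8-dimethylnona-2,4-dien-1-ol F6, and MnO2 oxidation gives dienal 13.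

Step 9. The phosphonate anion may deprotonate the dienal at its vinylogous positions, eroding olefin geometry or the ethyl-bearing stereocentre, or the new alkene may form with incomplete E selectivity. The fallback sets out from 13 and comes back at 15. Takai iodo-olefination (CrCl2, CHI3, THF, 0 °C) should give (1E,3E,5E,7S,8R,9S)-8,10-bis(TBS-oxy)-3,7-diethyl-1-iodo-5,9-dimethyldeca-1,3,5-triene F7. Suzuki–Miyaura coupling with phenylboronic acid (Pd(PPh3)4, aq. K3PO4, THF) then gives triene 15 with retention of geometry.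

**Further compounds**

F1 | step 12 | ethyl 2-(triphenylphosphoranylidene)butanoate | CCOC(=O)C(CC)=P(c1ccccc1)(c1ccccc1)c1ccccc1
F2 | step 12 | ethyl (2E,4S,5S,6S,7E,9E,11E)-5-(TBS-oxy)-2,6,10-triethyl-4,8-dimethyl-12-phenyldodeca-2,7,9,11-tetraenoate | CC[C@@H](/C=C(C)/C=C(CC)/C=C/c1ccccc1)[C@@H](O[Si](C)(C)C(C)(C)C)[C@@H](C)/C=C(\CC)C(=O)OCC
F3 | step 12 | ethyl (1S,2S,3S,3aR,4R,5S,7aR)-2-(TBS-oxy)-1,4,5-triethyl-3,7-dimethyl-5-[(E)-2-phenylethenyl]-2,3,3a,4,5,7a-hexahydro-1H-indene-4-carboxylate | CC[C@@H]1[C@@H](O[Si](C)(C)C(C)(C)C)[C@@H](C)[C@H]2[C@H]1C(C)=C[C@@](/C=C/c1ccccc1)(CC)[C@]2(CC)C(=O)OCC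
F4 | step 12 | [(1S,2S,3S,3aR,4R,5S,7aR)-2-(TBS-oxy)-1,4,5-triethyl-3,7-dimethyl-5-[(E)-2-phenylethenyl]-2,3,3a,4,5,7a-hexahydro-1H-inden-4-yl]methanol | CC[C@@H]1[C@@H](O[Si](C)(C)C(C)(C)C)[C@@H](C)[C@H]2[C@H]1C(C)=C[C@@](/C=C/c1ccccc1)(CC)[C@]2(CC)CO
F5 | step 8 | ethyl (2E,4E,6S,7R,8S)-7,9-bis(TBS-oxy)-2,6-diethyl-4,8-dimethylnona-2,4-dienoate | CC[C@@H](/C=C(C)/C=C(CC)/C(=O)OCC)[C@@H](O[Si](C)(C)C(C)(C)C)[C@@H](C)CO[Si](C)(C)C(C)(C)C
F6 | step 8 | (2E,4E,6S,7R,8S)-7,9-bis(TBS-oxy)-2,6-diethyl-4,8-dimethylnona-2,4-dien-1-ol | CC[C@@H](/C=C(C)/C=C(CC)/CO)[C@@H](O[Si](C)(C)C(C)(C)C)[C@@H](C)CO[Si](C)(C)C(C)(C)C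
F7 | step 9 | (1E,3E,5E,7S,8R,9S)-8,10-bis(TBS-oxy)-3,7-diethyl-1-iodo-5,9-dimethyldeca-1,3,5-triene | CC[C@@H](/C=C(C)/C=C(CC)/C=C/I)[C@@H](O[Si](C)(C)C(C)(C)C)[C@@H](C)CO[Si](C)(C)C(C)(C)C
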